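Assumption: the SMILES has no stereocentre and no stereogenic double bond, so the compound is achiral and there is no enantiomer to select; the side chain is read as unbranched nonadecyl (19 carbons), C25H42O2 overall.

**Retrosynthetic overview**

1. Building blocks: hydroquinone (1), a bulk aromatic feedstock, and eicosanoic (arachidic) acid (2), a C20 fatty acid.
2. Oxidative dearomatisation of 1 in the flask gives 1,4-benzoquinone (3), a D2h-symmetric radical acceptor with four equivalent C–H positions.
3. Key disconnection: the ring-C–CH2 bond of 2-nonadecyl-1,4-benzoquinone (4, the target) is cut back to 3 and the nonadecyl radical released from 2 by loss of CO2 (silver/persulfate radical decarboxylation); the single C–H alkylation breaks the symmetry of 3.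
4. Ring formation: none. The only ring, the six-membered carbocycle, is carried through from 1; there is no stereocentre to set.

**Route**

Step 1
Reactants: 1 hydroquinone (benzene-1,4-diol); 2 eicosanoic acid (arachidic acid, unbranched C19H39–COOH)
Product: 4 2-nonadecyl-1,4-benzoquinone (2-nonadecylcyclohexa-2,5-diene-1,4-dione), via 1,4-benzoquinone 3 (not isolated)
Conditions: 1 (2.5 equiv), (NH4)2S2O8 (2.6 equiv), AgNO3 (0.3 equiv), MeCN/H2O 1:1, 40 °C, 1 h, until 1 is consumed; then 2 (1.0 equiv) in warm MeCN, 75 °C, (NH4)2S2O8 (1.5 equiv) in H2O added over 1 h, then 1 h at 75 °C; hexane/EtOAc extraction, silica, recrystallisation from EtOH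
Reagents that add atoms: none
Why: Proposed new method: persulfate with catalytic AgNO3 first oxidises 1 to 3 (two-electron dearomatisation, completed before 2 is added so that no phenolic hydrogen donor is left to quench radicals), then divalent silver formed from AgNO3 and persulfate oxidises the carboxylate of 2, CO2 is lost, and the nucleophilic primary nonadecyl radical adds to one of the four equivalent C–H positions of electron-poor 3, the adduct radical being re-oxidised to the quinone level, while the excess of 3 and the deactivating, hindering alkyl group suppress a second alkylation; the closest known reaction type is the Jacobsen–Torssell (Minisci-type) silver/persulfate decarboxylative alkylation of preformed quinones, telescoped here with the known persulfate oxidation of a hydroquinone; no stereocentre is formed.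

**Compound list**

1 | hydroquinone (benzene-1,4-diol) | Oc1ccc(O)cc1 | starting material
2 | eicosanoic acid (arachidic acid) | CCCCCCCCCCCCCCCCCCCC(=O)O | starting material
3 | 1,4-benzoquinone (cyclohexa-2,5-diene-1,4-dione) | O=C1C=CC(=O)C=C1 | intermediate
4 | 2-nonadecyl-1,4-benzoquinone (2-nonadecylcyclohexa-2,5-diene-1,4-dione) | CCCCCCCCCCCCCCCCCCCC1=CC(=O)C=CC1=O | target

**Totals**

Total step count: 1. Longest linear sequence: 1 step.

**Steps most likely to fail**

The route consists of step 1 alone, so it is the only entry. Its failure modes, in order of likelihood, are:

- Incomplete oxidation of 1 before the radical stage: residual hydroquinone donates hydrogen to the nonadecyl radical (giving nonadecane) and reduces the silver catalyst.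
- Poor solubility of waxy 2 in aqueous MeCN, together with slow trapping of a primary radical, which lowers conversion.
- Dialkylation to 2,5- and 2,6-dinonadecylquinones and oxidative decay of 3, which lower the isolated yield.

Fallback for step 1 (sets out from 1, comes back to the route at 4): this replaces the radical C–H alkylation of the quinone with a polar C–C bond formation on the protected arene, followed by a late oxidative dearomatisation. Compound 1 is O-methylated twice (MeI, K2CO3, acetone, reflux) to 1,4-dimethoxybenzene F1. F1 is ortho-lithiated (n-BuLi, TMEDA, THF, 0 °C) to 2,5-dimethoxyphenyllithium F2. Without isolation, F2 is alkylated with 1-bromononadecane (CCCCCCCCCCCCCCCCCCCBr; 0 °C to room temperature) to 1,4-dimethoxy-2-nonadecylbenzene F3. Oxidative demethylation of F3 with (NH4)2Ce(NO3)6 in MeCN/H2O/CH2Cl2 at 0 °C then gives 4, with both quinone oxygens supplied by water. The sequence is three operations, each a standard reaction type: Williamson ether synthesis, directed ortho-metalation with SN2 alkylation, and oxidative demethylation of a para-dimethoxyarene.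

**Further compounds**

F1 | step 1 | 1,4-dimethoxybenzene | COc1ccc(OC)cc1
F2 | step 1 | 2,5-dimethoxyphenyllithium | [Li]c1cc(OC)ccc1OC
F3 | step 1 | 1,4-dimethoxy-2-nonadecylbenzene | CCCCCCCCCCCCCCCCCCCc1cc(OC)ccc1OC
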